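**Plan**

1. Retrosynthesis: the carbamate and silyl ethers come off last. The E‑trisubstituted C8=C9 alkene is traced back to a C8≡C9 ring alkyne with a free C7 hydroxyl, and the 19‑membered lactam is opened at that triple bond to a seco diyne with two methyl‑capped alkynes.
2. The seco diyne is cut at C3–C4 (B‑alkyl Suzuki–Miyaura) and N–C1 (acylation) into a C4–C8 enyne, (E)‑3‑iodo‑2‑methylacrylic acid (C1–C3) and a C9–C21 aniline. The aniline is cut at C10–C11 (allenylstannane propargylation), C12–C13 (olefination) and C15–C16 (Negishi).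
3. Forward: arene and C13–C15 are joined first, the chain is grown to the α‑methoxy aldehyde, propargylated, reduced to the aniline and acylated. The enyne is then attached, and the only ring, the 19‑membered lactam, closes by alkyne metathesis; alkene, carbamate and deprotection follow.
4. Stereochemistry: C14 from the (R)‑hydroxy ester; C12 from oxazolidinone‑directed enolate hydroxylation; C10/C11 from the allenylstannane made from but‑3‑yn‑2‑ol (syn, matched with Felkin–Anh control); C6/C7 from a Z‑crotylborane with isopinocampheyl groups; 2E from the iodoacrylic acid; 8E from hydroxyl‑directed trans‑hydrostannation and methyl Stille coupling.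
5. Enabling feature: in the 19‑membered ansa lactam (C1 amide carbonyl, C2–C15 chain, C16–C21 arene, N on C20) the E‑trisubstituted C8=C9 alkene carries its methyl on C8 beside oxygenated C7, so it maps onto a ring alkyne with a propargylic hydroxyl.

Key step: step 22

Assumption: 3‑bromo‑5‑nitrophenol, (4S)‑4‑benzyl‑3‑(chloroacetyl)oxazolidin‑2‑one, (E)‑3‑iodo‑2‑methylacrylic acid and but‑2‑ynal are taken as purchasable; the ansamycin numbering above is used for all chain positions.
Abbreviations: TIPS = triisopropylsilyl, TBS = tert‑butyldimethylsilyl, TES = triethylsilyl, Ipc = isopinocampheyl, 9‑BBN = 9‑borabicyclo[3.3.1]nonane.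

**Route**

Step 1
Reactants: 1 but-3-yn-2-ol
Product: 3 pent-3-yn-2-ol, via dilithio alkynolate 2 (not isolated)
Conditions: n-BuLi (2.1 equiv), THF, −78 → 0 °C; MeI, −78 °C → rt; H2O
Reagents that add atoms: iodomethane, CI
Why: Double deprotonation gives the alkoxide–acetylide, whose carbon terminus is alkylated selectively by MeI (acetylide C‑alkylation), the carbinol stereocentre not being touched.

Step 2
Reactants: 3 pent-3-yn-2-ol
Product: 4 pent-3-yn-2-yl methanesulfonate
Conditions: MsCl, Et3N, CH2Cl2, −78 °C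
Reagents that add atoms: methanesulfonyl chloride, CS(=O)(=O)Cl
Why: O‑Sulfonylation of the secondary propargylic alcohol proceeds without breaking the C–O bond, so the configuration is kept.

Step 3
Reactants: 4 pent-3-yn-2-yl methanesulfonate
Product: 5 tributyl(penta-2,3-dien-2-yl)stannane
Conditions: Bu3SnH, LiN(iPr)2, THF, 0 °C; CuBr·SMe2, −78 °C; then 4, −78 °C
Reagents that add atoms: tributyltin hydride, CCCC[SnH](CCCC)CCCC
Why: The stannylcopper reagent displaces the propargylic mesylate in an anti SN2' sense, which transfers the central chirality of 4 to the allene axis.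

Step 4
Reactants: 6 3-bromo-5-nitrophenol
Product: 7 (3-bromo-5-nitrophenoxy)triisopropylsilane
Conditions: TIPSCl, imidazole, DMF, rt
Reagents that add atoms: chlorotriisopropylsilane, CC(C)[Si](Cl)(C(C)C)C(C)C
Why: Imidazole‑mediated silylation of the acidic phenol gives a bulky aryl silyl ether that should last to the final step.

Step 5
Reactants: 8 methyl (R)-3-hydroxy-2-methylpropanoate
Product: 9 methyl (S)-3-iodo-2-methylpropanoate
Conditions: I2, PPh3, imidazole, CH2Cl2, 0 °C → rt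
Reagents that add atoms: iodine, II
Why: Appel‑type iodination converts the primary alcohol through its alkoxyphosphonium salt by SN2 attack of iodide, away from the stereocentre (the descriptor changes only by priority).

Step 6
Reactants: 9 methyl (S)-3-iodo-2-methylpropanoate; 7 (3-bromo-5-nitrophenoxy)triisopropylsilane
Product: 11 methyl (2R)-2-methyl-3-[3-nitro-5-(triisopropylsilyloxy)phenyl]propanoate, via alkylzinc iodide 10 (not isolated)
Conditions: Zn dust (I2-activated), DMF, rt; supernatant transferred to 7, Pd(OAc)2 (3 mol %), SPhos (6 mol %), DMF, rt → 40 °C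
Reagents that add atoms: none
Why: Zinc inserts into the primary C–I bond and the ester‑stabilised alkylzinc couples with the electron‑poor aryl bromide (Negishi coupling), forming C15–C16 without touching the C14 stereocentre; the nitro group is tolerated once excess zinc is left behind.

Step 7
Reactants: 11 methyl (2R)-2-methyl-3-[3-nitro-5-(triisopropylsilyloxy)phenyl]propanoate
Product: 12 (2R)-2-methyl-3-[3-nitro-5-(triisopropylsilyloxy)phenyl]propanal
Conditions: iBu2AlH (1.1 equiv), CH2Cl2, −78 °C; MeOH, aq. potassium sodium tartrate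
Reagents that add atoms: none
Why: At −78 °C the hydride reduction stops at the aluminium hemiacetal of the α‑branched methyl ester, which releases the aldehyde on work‑up, while the nitroarene reacts far more slowly.

Step 8
Reactants: 13 (4S)-4-benzyl-3-(chloroacetyl)-1,3-oxazolidin-2-one
Product: 14 diethyl {2-[(4S)-4-benzyl-2-oxo-1,3-oxazolidin-3-yl]-2-oxoethyl}phosphonate
Conditions: P(OEt)3 (neat), 130 °C
Reagents that add atoms: triethyl phosphite, CCOP(OCC)OCC
Why: Michaelis–Arbuzov reaction of the α‑chloro imide gives the phosphonate that carries the auxiliary needed later for C12.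

Step 9
Reactants: 12 (2R)-2-methyl-3-[3-nitro-5-(triisopropylsilyloxy)phenyl]propanal; 14 diethyl {2-[(4S)-4-benzyl-2-oxo-1,3-oxazolidin-3-yl]-2-oxoethyl}phosphonate
Product: 15 (4S)-4-benzyl-3-{(2E,4R)-4-methyl-5-[3-nitro-5-(triisopropylsilyloxy)phenyl]pent-2-enoyl}-1,3-oxazolidin-2-one
Conditions: LiCl, iPr2NEt, MeCN, rt
Reagents that add atoms: none
Why: Horner–Wadsworth–Emmons olefination under mild LiCl/amine conditions gives the E‑enoyl imide (C12=C13) without epimerising the α‑methyl aldehyde.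

Step 10
Reactants: 15 (4S)-4-benzyl-3-{(2E,4R)-4-methyl-5-[3-nitro-5-(triisopropylsilyloxy)phenyl]pent-2-enoyl}-1,3-oxazolidin-2-one
Product: 16 (4S)-4-benzyl-3-{(4S)-4-methyl-5-[3-nitro-5-(triisopropylsilyloxy)phenyl]pentanoyl}-1,3-oxazolidin-2-one
Conditions: H2 (3 bar), RhCl(PPh3)3 (10 mol %), toluene/EtOH, rt
Reagents that add atoms: none
Why: Homogeneous hydrogenation with the rhodium phosphine chloride saturates the disubstituted alkene while leaving the nitro group and silyl ether alone (the C14 descriptor changes only by priority).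

Step 11
Reactants: 16 (4S)-4-benzyl-3-{(4S)-4-methyl-5-[3-nitro-5-(triisopropylsilyloxy)phenyl]pentanoyl}-1,3-oxazolidin-2-one
Product: 18 (4S)-4-benzyl-3-{(2S,4R)-2-hydroxy-4-methyl-5-[3-nitro-5-(triisopropylsilyloxy)phenyl]pentanoyl}-1,3-oxazolidin-2-one, via sodium Z-enolate 17 (not isolated)
Conditions: NaN(SiMe3)2, THF, −78 °C; 2-(benzenesulfonyl)-3-phenyloxaziridine, −78 °C; AcOH
Reagents that add atoms: 2-(benzenesulfonyl)-3-phenyloxaziridine, O=S(=O)(c1ccccc1)N1OC1c1ccccc1
Why: Auxiliary‑directed enolate hydroxylation: the chelated Z‑enolate is oxidised by the N‑sulfonyloxaziridine on the face opposite the benzyl group, which sets C12 as (S).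

Step 12
Reactants: 18 (4S)-4-benzyl-3-{(2S,4R)-2-hydroxy-4-methyl-5-[3-nitro-5-(triisopropylsilyloxy)phenyl]pentanoyl}-1,3-oxazolidin-2-one
Product: 19 (4S)-4-benzyl-3-{(2S,4R)-2-methoxy-4-methyl-5-[3-nitro-5-(triisopropylsilyloxy)phenyl]pentanoyl}-1,3-oxazolidin-2-one
Conditions: Me3OBF4, 1,8-bis(dimethylamino)naphthalene, 4 Å MS, CH2Cl2, rt
Reagents that add atoms: trimethyloxonium tetrafluoroborate, C[O+](C)C.F[B-](F)(F)F
Why: O‑Methylation with the oxonium salt and a non‑nucleophilic amine base avoids enolisation, so the α‑stereocentre is kept.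

Step 13
Reactants: 19 (4S)-4-benzyl-3-{(2S,4R)-2-methoxy-4-methyl-5-[3-nitro-5-(triisopropylsilyloxy)phenyl]pentanoyl}-1,3-oxazolidin-2-one
Product: 20 (2S,4R)-2-methoxy-4-methyl-5-[3-nitro-5-(triisopropylsilyloxy)phenyl]pentan-1-ol
Conditions: LiBH4, MeOH (1 equiv), THF, 0 °C
Reagents that add atoms: none
Why: Reductive cleavage of the imide releases the primary alcohol and the recoverable auxiliary, and borohydride does not reduce the nitroarene.

Step 14
Reactants: 20 (2S,4R)-2-methoxy-4-methyl-5-[3-nitro-5-(triisopropylsilyloxy)phenyl]pentan-1-ol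
Product: 21 (2S,4R)-2-methoxy-4-methyl-5-[3-nitro-5-(triisopropylsilyloxy)phenyl]pentanal
Conditions: Dess–Martin periodinane, CH2Cl2, 0 °C → rt
Reagents that add atoms: none
Why: Dess–Martin oxidation gives the α‑methoxy aldehyde under non‑basic conditions that should not epimerise C12; the aldehyde is used at once.

Step 15
Reactants: 21 (2S,4R)-2-methoxy-4-methyl-5-[3-nitro-5-(triisopropylsilyloxy)phenyl]pentanal; 5 tributyl(penta-2,3-dien-2-yl)stannane of the handedness required for 22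
Product: 22 (4S,5R,6S,8R)-6-methoxy-4,8-dimethyl-9-[3-nitro-5-(triisopropylsilyloxy)phenyl]non-2-yn-5-ol
Conditions: BF3·OEt2, CH2Cl2, −78 °C; aq. NaHCO3
Reagents that add atoms: none
Why: Lewis‑acid‑promoted anti‑SE2' propargylation through an open transition state makes the new C10–C11 bond and gives the syn C10/C11 pair, and with the appropriate hand of 5 the reagent sense coincides with Felkin–Anh (non‑chelate) attack on the α‑methoxy aldehyde, so C10 (S) and C11 (R) form in the matched case with the methyl‑capped alkyne already in place.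

Step 16
Reactants: 22 (4S,5R,6S,8R)-6-methoxy-4,8-dimethyl-9-[3-nitro-5-(triisopropylsilyloxy)phenyl]non-2-yn-5-ol
Product: 23 tert-butyl{[(4S,5R,6S,8R)-6-methoxy-4,8-dimethyl-9-[3-nitro-5-(triisopropylsilyloxy)phenyl]non-2-yn-5-yl]oxy}dimethylsilane
Conditions: TBSOTf, 2,6-lutidine, CH2Cl2, −78 → 0 °C
Reagents that add atoms: tert-butyldimethylsilyl trifluoromethanesulfonate, CC(C)(C)[Si](C)(C)OS(=O)(=O)C(F)(F)F
Why: The silyl triflate is reactive enough for the hindered C11 hydroxyl, which must stay masked so that only C7–OH can later direct the hydrostannation and take the carbamate.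

Step 17
Reactants: 23 tert-butyl{[(4S,5R,6S,8R)-6-methoxy-4,8-dimethyl-9-[3-nitro-5-(triisopropylsilyloxy)phenyl]non-2-yn-5-yl]oxy}dimethylsilane
Product: 24 3-[(2R,4S,5R,6S)-5-(tert-butyldimethylsilyloxy)-4-methoxy-2,6-dimethylnon-7-yn-1-yl]-5-(triisopropylsilyloxy)aniline
Conditions: Zn dust, AcOH, THF, 0 °C → rt
Reagents that add atoms: none
Why: Dissolving‑metal reduction of the nitro group to the aniline spares the internal alkyne and both silyl ethers.

Step 18
Reactants: 24 3-[(2R,4S,5R,6S)-5-(tert-butyldimethylsilyloxy)-4-methoxy-2,6-dimethylnon-7-yn-1-yl]-5-(triisopropylsilyloxy)aniline; 25 (2E)-3-iodo-2-methylprop-2-enoic acid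
Product: 27 (2E)-N-{3-[(2R,4S,5R,6S)-5-(tert-butyldimethylsilyloxy)-4-methoxy-2,6-dimethylnon-7-yn-1-yl]-5-(triisopropylsilyloxy)phenyl}-3-iodo-2-methylprop-2-enamide, via acid chloride 26 (not isolated)
Conditions: 25, 1-chloro-N,N,2-trimethylprop-1-en-1-amine, CH2Cl2, 0 °C → rt; then 24, pyridine, 0 °C
Reagents that add atoms: none
Why: The acid is turned into its chloride under neutral conditions with the α‑chloroenamine and N‑acylates the aniline, with the E vinyl iodide carried over unchanged.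

Step 19
Reactants: 28 but-2-ynal
Product: 30 (3S,4R)-3-methylhept-1-en-5-yn-4-ol, via bis(isopinocampheyl)borinate 29 (not isolated)
Conditions: (Z)-but-2-ene, KOtBu, n-BuLi, THF, −78 → −45 °C; (+)-Ipc2BOMe [from (−)-α-pinene], −78 °C; BF3·OEt2; 28, −78 °C; then NaOH, H2O2
Reagents that add atoms: (Z)-but-2-ene, C/C=C\C
Why: Asymmetric crotylboration through a closed chair transition state: the Z‑crotyl geometry gives the syn C6/C7 pair and the isopinocampheyl groups direct attack to the Re face of the ynal, setting C6 (S) and C7 (R) with the second methyl‑capped alkyne already present.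

Step 20
Reactants: 30 (3S,4R)-3-methylhept-1-en-5-yn-4-ol
Product: 31 triethyl{[(3S,4R)-3-methylhept-1-en-5-yn-4-yl]oxy}silane
Conditions: TESCl, imidazole, CH2Cl2, 0 °C
Reagents that add atoms: chlorotriethylsilane, CC[Si](Cl)(CC)CC
Why: The labile TES ether protects C7–OH through coupling and metathesis and can later be removed in the presence of the TBS and TIPS ethers.

Step 21
Reactants: 31 triethyl{[(3S,4R)-3-methylhept-1-en-5-yn-4-yl]oxy}silane; 27 (2E)-N-{3-[(2R,4S,5R,6S)-5-(tert-butyldimethylsilyloxy)-4-methoxy-2,6-dimethylnon-7-yn-1-yl]-5-(triisopropylsilyloxy)phenyl}-3-iodo-2-methylprop-2-enamide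
Product: 33 seco anilide diyne (2E,6S,7R,10S,11R,12S,14R; prop-1-ynyl groups on C7 and C10; 7-OTES; 11-OTBS; 18-OTIPS), via B-alkyl-9-BBN borane 32 (not isolated)
Conditions: 9-BBN dimer, THF, rt; then 27, Pd(dppf)Cl2 (10 mol %), AsPh3, K3PO4 (3 M aq.), DMF, rt
Reagents that add atoms: none
Why: 9‑BBN hydroborates the terminal alkene much faster than the internal alkyne, and the B‑alkyl borane undergoes Suzuki–Miyaura coupling with the E vinyl iodide with retention of geometry, forming C3–C4.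

Step 22
Reactants: 33 seco anilide diyne
Product: 34 19-membered cycloalkyne lactam (C8≡C9; 7-OTES; 11-OTBS; 12-OMe; 18-OTIPS; 2E,6S,7R,10S,11R,12S,14R)
Conditions: [Mo(≡CC6H4-4-OMe)(OSiPh3)3] (15 mol %), powdered 5 Å MS, toluene (2 mM), 80 °C
Reagents that add atoms: none
Why: The molybdenum alkylidyne adds to one methyl‑capped alkyne in a [2+2] manner, the metallacyclobutadiene opens to a substrate‑bound alkylidyne, and the same sequence at the second alkyne releases the cycloalkyne, while the but‑2‑yne formed is taken up by the 5 Å sieves and drives the equilibrium. The closest known reaction type is ring‑closing alkyne metathesis of methyl‑capped diynes with silanolate‑ligated molybdenum alkylidynes. The 19‑membered ring closes end to end at C8–C9 as an unstrained macrocyclic alkyne under high dilution, helped by the rigid E‑enamide and the meta‑bridged arene. No stereocentre is formed, and because a triple bond has no geometry no E/Z mixture can arise. The step needs alkyne over alkene selectivity (intrinsic to the alkylidyne, so C2=C3 is not touched), tolerance of the secondary anilide and the three silyl ethers (known for this catalyst class with amide substrates), and cyclisation over oligomerisation, which dilution and the reversibility of the process secure despite the two branched propargylic positions.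

Step 23
Reactants: 34 19-membered cycloalkyne lactam
Product: 35 cycloalkyne lactam with free C7 hydroxyl (11-OTBS; 18-OTIPS)
Conditions: PPTS (cat.), MeOH/CH2Cl2, 0 °C
Reagents that add atoms: none
Why: Acid‑catalysed methanolysis cleaves the secondary TES ether much faster than the hindered secondary TBS ether or the aryl TIPS ether.

Step 24
Reactants: 35 cycloalkyne lactam with free C7 hydroxyl
Product: 36 (8Z)-8-(tributylstannyl) cycloalkene lactam (7-OH; 11-OTBS; 18-OTIPS)
Conditions: [Cp*RuCl]4 (5 mol %), Bu3SnH (1.2 equiv, slow addition), CH2Cl2, rt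
Reagents that add atoms: tributyltin hydride, CCCC[SnH](CCCC)CCCC
Why: Ruthenium‑catalysed trans‑hydrostannation: hydrogen bonding of the C7 hydroxyl to the chloride ligand steers tin to the proximal carbon C8 and hydrogen to C9 by anti addition, which places C7 and C10 trans across the new alkene.

Step 25
Reactants: 36 (8Z)-8-(tributylstannyl) cycloalkene lactam
Product: 37 (8E)-8-methyl macrolactam allylic alcohol (7-OH; 11-OTBS; 18-OTIPS)
Conditions: MeI, Pd(PPh3)4 (10 mol %), Cu(O2CC4H3S) (copper thiophene-2-carboxylate), [NBu4][Ph2PO2], DMF, rt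
Reagents that add atoms: iodomethane, CI
Why: Copper‑assisted Stille coupling exchanges tin for methyl with retention of alkene geometry, the phosphinate salt taking up the tin, to give the E‑trisubstituted C8=C9 alkene with its methyl on C8.

Step 26
Reactants: 37 (8E)-8-methyl macrolactam allylic alcohol
Product: 39 C7 carbamate with 11-OTBS and 18-OTIPS, via N-trichloroacetyl carbamate 38 (not isolated)
Conditions: Cl3CC(O)NCO, CH2Cl2, 0 °C; then neutral Al2O3, rt
Reagents that add atoms: trichloroacetyl isocyanate, O=C=NC(=O)C(Cl)(Cl)Cl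
Why: The only free hydroxyl (C7) adds to the acyl isocyanate, and the trichloroacetyl group is hydrolysed on neutral alumina to the primary carbamate without exposing the aryl silyl ether to base.

Step 27
Reactants: 39 C7 carbamate with 11-OTBS and 18-OTIPS
Product: 40 CNP0247621.1 (target)
Conditions: HF·pyridine, pyridine, THF, 0 °C → rt
Reagents that add atoms: none
Why: Buffered fluoride cleaves the aryl TIPS and secondary TBS ethers and should leave the allylic carbamate, the enamide and both alkenes intact.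

**Compound list**

1 | but-3-yn-2-ol (one enantiomer; stereochemistry not shown in 1–5) | C#CC(C)O | starting material
2 | dilithium but-3-yn-4-id-2-olate (O,C-dilithio derivative of 1) | [Li]C#CC(C)O[Li] | intermediate
3 | pent-3-yn-2-ol | CC#CC(C)O | intermediate
4 | pent-3-yn-2-yl methanesulfonate | CC#CC(C)OS(C)(=O)=O | intermediate
5 | tributyl(penta-2,3-dien-2-yl)stannane | CC([Sn](CCCC)(CCCC)CCCC)=C=C([H])C | intermediate
6 | 3-bromo-5-nitrophenol | Oc1cc(Br)cc([N+](=O)[O-])c1 | starting material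
7 | (3-bromo-5-nitrophenoxy)triisopropylsilane | CC(C)[Si](Oc1cc(Br)cc([N+](=O)[O-])c1)(C(C)C)C(C)C | intermediate
8 | methyl (R)-3-hydroxy-2-methylpropanoate | COC(=O)[C@H](C)CO | starting material
9 | methyl (S)-3-iodo-2-methylpropanoate | COC(=O)[C@H](C)CI | intermediate
10 | [(2S)-3-methoxy-2-methyl-3-oxopropyl]zinc iodide | COC(=O)[C@H](C)C[Zn]I | intermediate
11 | methyl (2R)-2-methyl-3-[3-nitro-5-(triisopropylsilyloxy)phenyl]propanoate | COC(=O)[C@H](C)Cc1cc(O[Si](C(C)C)(C(C)C)C(C)C)cc([N+](=O)[O-])c1 | intermediate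
12 | (2R)-2-methyl-3-[3-nitro-5-(triisopropylsilyloxy)phenyl]propanal | O=C[C@H](C)Cc1cc(O[Si](C(C)C)(C(C)C)C(C)C)cc([N+](=O)[O-])c1 | intermediate
13 | (4S)-4-benzyl-3-(chloroacetyl)-1,3-oxazolidin-2-one | O=C(CCl)N1[C@@H](Cc2ccccc2)COC1=O | starting material
14 | diethyl {2-[(4S)-4-benzyl-2-oxo-1,3-oxazolidin-3-yl]-2-oxoethyl}phosphonate | CCOP(=O)(OCC)CC(=O)N1[C@@H](Cc2ccccc2)COC1=O | intermediate
15 | (4S)-4-benzyl-3-{(2E,4R)-4-methyl-5-[3-nitro-5-(triisopropylsilyloxy)phenyl]pent-2-enoyl}-1,3-oxazolidin-2-one | O=C(/C=C/[C@H](C)Cc1cc(O[Si](C(C)C)(C(C)C)C(C)C)cc([N+](=O)[O-])c1)N1[C@@H](Cc2ccccc2)COC1=O | intermediate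
16 | (4S)-4-benzyl-3-{(4S)-4-methyl-5-[3-nitro-5-(triisopropylsilyloxy)phenyl]pentanoyl}-1,3-oxazolidin-2-one | O=C(CC[C@H](C)Cc1cc(O[Si](C(C)C)(C(C)C)C(C)C)cc([N+](=O)[O-])c1)N1[C@@H](Cc2ccccc2)COC1=O | intermediate
17 | sodium (Z)-enolate of 16 | [Na]O/C(=C\C[C@H](C)Cc1cc(O[Si](C(C)C)(C(C)C)C(C)C)cc([N+](=O)[O-])c1)N1[C@@H](Cc2ccccc2)COC1=O | intermediate
18 | (4S)-4-benzyl-3-{(2S,4R)-2-hydroxy-4-methyl-5-[3-nitro-5-(triisopropylsilyloxy)phenyl]pentanoyl}-1,3-oxazolidin-2-one | O=C([C@@H](O)C[C@H](C)Cc1cc(O[Si](C(C)C)(C(C)C)C(C)C)cc([N+](=O)[O-])c1)N1[C@@H](Cc2ccccc2)COC1=O | intermediate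
19 | (4S)-4-benzyl-3-{(2S,4R)-2-methoxy-4-methyl-5-[3-nitro-5-(triisopropylsilyloxy)phenyl]pentanoyl}-1,3-oxazolidin-2-one | O=C([C@@H](OC)C[C@H](C)Cc1cc(O[Si](C(C)C)(C(C)C)C(C)C)cc([N+](=O)[O-])c1)N1[C@@H](Cc2ccccc2)COC1=O | intermediate
20 | (2S,4R)-2-methoxy-4-methyl-5-[3-nitro-5-(triisopropylsilyloxy)phenyl]pentan-1-ol | OC[C@@H](OC)C[C@H](C)Cc1cc(O[Si](C(C)C)(C(C)C)C(C)C)cc([N+](=O)[O-])c1 | intermediate
21 | (2S,4R)-2-methoxy-4-methyl-5-[3-nitro-5-(triisopropylsilyloxy)phenyl]pentanal | O=C[C@@H](OC)C[C@H](C)Cc1cc(O[Si](C(C)C)(C(C)C)C(C)C)cc([N+](=O)[O-])c1 | intermediate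
22 | (4S,5R,6S,8R)-6-methoxy-4,8-dimethyl-9-[3-nitro-5-(triisopropylsilyloxy)phenyl]non-2-yn-5-ol | CC#C[C@H](C)[C@@H](O)[C@@H](OC)C[C@H](C)Cc1cc(O[Si](C(C)C)(C(C)C)C(C)C)cc([N+](=O)[O-])c1 | intermediate
23 | tert-butyl{[(4S,5R,6S,8R)-6-methoxy-4,8-dimethyl-9-[3-nitro-5-(triisopropylsilyloxy)phenyl]non-2-yn-5-yl]oxy}dimethylsilane | CC#C[C@H](C)[C@@H](O[Si](C)(C)C(C)(C)C)[C@@H](OC)C[C@H](C)Cc1cc(O[Si](C(C)C)(C(C)C)C(C)C)cc([N+](=O)[O-])c1 | intermediate
24 | 3-[(2R,4S,5R,6S)-5-(tert-butyldimethylsilyloxy)-4-methoxy-2,6-dimethylnon-7-yn-1-yl]-5-(triisopropylsilyloxy)aniline | CC#C[C@H](C)[C@@H](O[Si](C)(C)C(C)(C)C)[C@@H](OC)C[C@H](C)Cc1cc(N)cc(O[Si](C(C)C)(C(C)C)C(C)C)c1 | intermediate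
25 | (2E)-3-iodo-2-methylprop-2-enoic acid | C/C(=C\I)C(=O)O | starting material
26 | (2E)-3-iodo-2-methylprop-2-enoyl chloride | C/C(=C\I)C(=O)Cl | intermediate
27 | (2E)-N-{3-[(2R,4S,5R,6S)-5-(tert-butyldimethylsilyloxy)-4-methoxy-2,6-dimethylnon-7-yn-1-yl]-5-(triisopropylsilyloxy)phenyl}-3-iodo-2-methylprop-2-enamide | CC#C[C@H](C)[C@@H](O[Si](C)(C)C(C)(C)C)[C@@H](OC)C[C@H](C)Cc1cc(NC(=O)/C(C)=C/I)cc(O[Si](C(C)C)(C(C)C)C(C)C)c1 | intermediate
28 | but-2-ynal | CC#CC=O | starting material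
29 | (3S,4R)-3-methylhept-1-en-5-yn-4-yl bis[(1S,2R,3S,5S)-isopinocampheyl]borinate | C=C[C@H](C)[C@@H](OB([C@H]1C[C@H]2C[C@@H]([C@@H]1C)C2(C)C)[C@H]1C[C@H]2C[C@@H]([C@@H]1C)C2(C)C)C#CC | intermediate
30 | (3S,4R)-3-methylhept-1-en-5-yn-4-ol | C=C[C@H](C)[C@@H](O)C#CC | intermediate
31 | triethyl{[(3S,4R)-3-methylhept-1-en-5-yn-4-yl]oxy}silane | C=C[C@H](C)[C@@H](O[Si](CC)(CC)CC)C#CC | intermediate
32 | 9-[(3S,4R)-3-methyl-4-(triethylsilyloxy)hept-5-yn-1-yl]-9-borabicyclo[3.3.1]nonane | C(C[C@H](C)[C@@H](O[Si](CC)(CC)CC)C#CC)B1C2CCCC1CCC2 | intermediate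
33 | seco anilide diyne, (2E,6S,7R)-N-{3-[(2R,4S,5R,6S)-5-(tert-butyldimethylsilyloxy)-4-methoxy-2,6-dimethylnon-7-yn-1-yl]-5-(triisopropylsilyloxy)phenyl}-2,6-dimethyl-7-(triethylsilyloxy)dec-2-en-8-ynamide | CC#C[C@H](C)[C@@H](O[Si](C)(C)C(C)(C)C)[C@@H](OC)C[C@H](C)Cc1cc(NC(=O)/C(C)=C/CC[C@H](C)[C@@H](O[Si](CC)(CC)CC)C#CC)cc(O[Si](C(C)C)(C(C)C)C(C)C)c1 | intermediate
34 | 19-membered cycloalkyne lactam: 2E alkene with 2-Me, 6S-Me, 7R-OTES, C8≡C9, 10S-Me, 11R-OTBS, 12S-OMe, 14R-Me, 18-OTIPS, N on C20 | CO[C@H]1C[C@H](C)Cc2cc(O[Si](C(C)C)(C(C)C)C(C)C)cc(c2)NC(=O)/C(C)=C/CC[C@H](C)[C@@H](O[Si](CC)(CC)CC)C#C[C@H](C)[C@H]1O[Si](C)(C)C(C)(C)C | intermediate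
35 | cycloalkyne lactam as 34 but with free 7R hydroxyl | CO[C@H]1C[C@H](C)Cc2cc(O[Si](C(C)C)(C(C)C)C(C)C)cc(c2)NC(=O)/C(C)=C/CC[C@H](C)[C@@H](O)C#C[C@H](C)[C@H]1O[Si](C)(C)C(C)(C)C | intermediate
36 | (2E,8Z)-8-(tributylstannyl) macrolactam: 7R-OH, Sn on C8, H on C9, 11R-OTBS, 18-OTIPS | CO[C@H]1C[C@H](C)Cc2cc(O[Si](C(C)C)(C(C)C)C(C)C)cc(c2)NC(=O)/C(C)=C/CC[C@H](C)[C@@H](O)/C([Sn](CCCC)(CCCC)CCCC)=C/[C@H](C)[C@H]1O[Si](C)(C)C(C)(C)C | intermediate
37 | (2E,8E)-8-methyl macrolactam: 7R-OH, 11R-OTBS, 18-OTIPS | CO[C@H]1C[C@H](C)Cc2cc(O[Si](C(C)C)(C(C)C)C(C)C)cc(c2)NC(=O)/C(C)=C/CC[C@H](C)[C@@H](O)/C(C)=C/[C@H](C)[C@H]1O[Si](C)(C)C(C)(C)C | intermediate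
38 | 7-O-[N-(trichloroacetyl)carbamoyl] derivative of 37 | CO[C@H]1C[C@H](C)Cc2cc(O[Si](C(C)C)(C(C)C)C(C)C)cc(c2)NC(=O)/C(C)=C/CC[C@H](C)[C@@H](OC(=O)NC(=O)C(Cl)(Cl)Cl)/C(C)=C/[C@H](C)[C@H]1O[Si](C)(C)C(C)(C)C | intermediate
39 | 7-O-carbamate of 37 (11R-OTBS, 18-OTIPS) | CO[C@H]1C[C@H](C)Cc2cc(O[Si](C(C)C)(C(C)C)C(C)C)cc(c2)NC(=O)/C(C)=C/CC[C@H](C)[C@@H](OC(N)=O)/C(C)=C/[C@H](C)[C@H]1O[Si](C)(C)C(C)(C)C | intermediate
40 | CNP0247621.1, (2E,6S,7R,8E,10S,11R,12S,14R) macrolactam with 7-O-carbamate, 11-OH, 12-OMe, 18-OH | CO[C@H]1C[C@H](C)Cc2cc(O)cc(c2)NC(=O)/C(C)=C/CC[C@H](C)[C@@H](OC(N)=O)/C(C)=C/[C@H](C)[C@H]1O | target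

**Step count and risks**

Total: 27 steps. Longest linear sequence: 20 steps (step 4 or 5, then 6, 7, 9–18, 21–27).

Steps most likely to fail:

1. Step 22 (ring‑closing alkyne metathesis). The alkylidyne may be lost by protonolysis at the anilide N–H, and the two α‑branched alkynes may engage so slowly that oligomerisation or catalyst decay wins over ring closure. Fallback, setting out from 23 and 31 and returning at 34: the triple bond is made before the amide exists and the ring is closed at C3–C4 instead. Alkyne cross‑metathesis of 23 with an excess of 31 (same molybdenum alkylidyne, 5 Å MS, toluene) would give the C8≡C9 nitro enyne F1. Reduction with Zn and NH4Cl in EtOH/H2O gives the aniline enyne F2, and acylation with acid chloride 26 and pyridine gives the iodoacrylamide enyne F3. 9‑BBN adds to the terminal alkene to give the borane F4, and intramolecular B‑alkyl Suzuki–Miyaura coupling (Pd(dppf)Cl2, AsPh3, K3PO4, DMF/THF, high dilution) closes the same 19‑membered ring to 34.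

2. Step 25 (methyl Stille coupling). Protodestannation of the hindered α‑hydroxy alkenylstannane or slow tin‑to‑copper transfer may return the disubstituted alkene instead of the methylated one. Fallback, setting out from 36 and returning at 37: the polarity of the coupling is reversed. Iododestannation of 36 with I2 in CH2Cl2 at 0 °C (retention of geometry) gives the (8Z)-8-iodo macrolactam F5, which is methylated by Negishi coupling with excess MeZnCl and Pd(PPh3)4 in THF to give 37.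

3. Step 19 (crotylboration of the ynal). Facial and syn/anti selectivity may erode with the small, reactive ynal, and the volatile product may be lost on separation from isopinocampheol. Fallback, setting out from 28 and returning at 31: a boron‑mediated syn‑aldol addition of (4R)-4-benzyl-3-propanoyl-1,3-oxazolidin-2-one (Bu2BOTf, iPr2NEt, CH2Cl2, −78 → 0 °C) to 28 gives the syn aldol imide F6 with both centres set by the auxiliary. Silylation with TESOTf and 2,6‑lutidine gives the silyl ether imide F7, LiBH4 reduction gives the primary alcohol F8, Dess–Martin oxidation gives the aldehyde F9, and Wittig methylenation with Ph3P=CH2 gives 31.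

**Further compounds**

F1 | step 22 | nitro enyne, triethyl{[(3S,4R,7S,8R,9S,11R)-8-(tert-butyldimethylsilyloxy)-9-methoxy-3,7,11-trimethyl-12-[3-nitro-5-(triisopropylsilyloxy)phenyl]dodec-1-en-5-yn-4-yl]oxy}silane | C=C[C@H](C)[C@@H](O[Si](CC)(CC)CC)C#C[C@H](C)[C@@H](O[Si](C)(C)C(C)(C)C)[C@@H](OC)C[C@H](C)Cc1cc(O[Si](C(C)C)(C(C)C)C(C)C)cc([N+](=O)[O-])c1
F2 | step 22 | aniline enyne (nitro group of F1 reduced to NH2) | C=C[C@H](C)[C@@H](O[Si](CC)(CC)CC)C#C[C@H](C)[C@@H](O[Si](C)(C)C(C)(C)C)[C@@H](OC)C[C@H](C)Cc1cc(N)cc(O[Si](C(C)C)(C(C)C)C(C)C)c1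
F3 | step 22 | iodoacrylamide enyne ((2E)-3-iodo-2-methylprop-2-enamide of F2) | C=C[C@H](C)[C@@H](O[Si](CC)(CC)CC)C#C[C@H](C)[C@@H](O[Si](C)(C)C(C)(C)C)[C@@H](OC)C[C@H](C)Cc1cc(NC(=O)/C(C)=C/I)cc(O[Si](C(C)C)(C(C)C)C(C)C)c1
F4 | step 22 | B-alkyl-9-BBN borane from hydroboration of the terminal alkene of F3 | C(C[C@H](C)[C@@H](O[Si](CC)(CC)CC)C#C[C@H](C)[C@@H](O[Si](C)(C)C(C)(C)C)[C@@H](OC)C[C@H](C)Cc1cc(NC(=O)/C(C)=C/I)cc(O[Si](C(C)C)(C(C)C)C(C)C)c1)B1C2CCCC1CCC2
F5 | step 25 | (2E,8Z)-8-iodo macrolactam (7R-OH, 11R-OTBS, 18-OTIPS) | CO[C@H]1C[C@H](C)Cc2cc(O[Si](C(C)C)(C(C)C)C(C)C)cc(c2)NC(=O)/C(C)=C/CC[C@H](C)[C@@H](O)/C(I)=C/[C@H](C)[C@H]1O[Si](C)(C)C(C)(C)C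
F6 | step 19 | (4R)-4-benzyl-3-[(2R,3R)-3-hydroxy-2-methylhex-4-ynoyl]-1,3-oxazolidin-2-one | O=C([C@H](C)[C@@H](O)C#CC)N1[C@H](Cc2ccccc2)COC1=O
F7 | step 19 | (4R)-4-benzyl-3-[(2R,3R)-2-methyl-3-(triethylsilyloxy)hex-4-ynoyl]-1,3-oxazolidin-2-one | O=C([C@H](C)[C@@H](O[Si](CC)(CC)CC)C#CC)N1[C@H](Cc2ccccc2)COC1=O
F8 | step 19 | (2S,3R)-2-methyl-3-(triethylsilyloxy)hex-4-yn-1-ol | OC[C@H](C)[C@@H](O[Si](CC)(CC)CC)C#CC
F9 | step 19 | (2R,3R)-2-methyl-3-(triethylsilyloxy)hex-4-ynal | O=C[C@H](C)[C@@H](O[Si](CC)(CC)CC)C#CC
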